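**Plan**

Locants: flavan half O1, C2–C8a (rings A, B); upper half primed: O1′, ketal C2′, carbinol C3′, ketone C4′ (rings A′, B′).
Cuts: five O-benzyl groups; then O1′–C2′ and C3′–OH (back to a 2-aryl-3-aroylbenzofuran); then O7–C7 and C8–C3′ together (back to a flavan 7,8-aryne and the enol O–C2′=C3′ unit of a β-diketone held as its phenyliodonium ylide); last O1–C2 and the chalcone C=C.
Enabling feature: the furan ring puts its oxygen on C7 and its carbon on C8, adjacent ring A carbons, with the pyran oxygen O1 on C8a next to C8. This is a 3-alkoxyaryne pattern that takes O at C7 and C at C8, and the O7–C2′–C3′ unit flanked by the C4′ ketone is an enolate oxygen and its α-carbon.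
Forward: chalcone, pyran ring of the flavan, 8-silyl-7-triflate, furan ring by aryne/ylide [3+2] annulation (joins both halves), pyranone ring by epoxidation and ketalisation, debenzylation.
Stereochemistry: C2 (S) from asymmetric transfer hydrogenation to the (R)-alcohol and Mitsunobu inversion; C3′ (R) from catalyst-controlled epoxidation of the benzofuran; C2′ (R) from the enforced cis fusion of the furan and pyranone rings.

Key step: step 12

Remark: 1, 4, 14 and 16 are taken as catalogue compounds; ylide 18 is drawn as its zwitterion.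

**Route**

Step 1
Reactants: 1 2,4,6-trihydroxybenzaldehyde
Product: 2 2,6-dihydroxy-4-(methoxymethoxy)benzaldehyde
Conditions: MOMCl (1.0 equiv), iPr2NEt, CH2Cl2, 0 °C
Reagents that add atoms: chloromethyl methyl ether (MOMCl), COCCl
Why: Selective phenol O-alkylation: the 4-hydroxyl, para to the formyl group, is the most acidic and least hindered, while the ortho hydroxyls are deactivated by chelation to the formyl oxygen, so one equivalent of MOMCl should etherify it first.

Step 2
Reactants: 2 2,6-dihydroxy-4-(methoxymethoxy)benzaldehyde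
Product: 3 2-(benzyloxy)-6-hydroxy-4-(methoxymethoxy)benzaldehyde
Conditions: BnBr (1.0 equiv), K2CO3, DMF, rt
Reagents that add atoms: benzyl bromide, BrCc1ccccc1
Why: Williamson etherification of one of the two equivalent ortho hydroxyls; the remaining hydroxyl stays chelated to the formyl group and should resist a second alkylation.

Step 3
Reactants: 3 2-(benzyloxy)-6-hydroxy-4-(methoxymethoxy)benzaldehyde; 4 1-[4-(benzyloxy)phenyl]ethan-1-one
Product: 5 (E)-1-[4-(benzyloxy)phenyl]-3-[2-(benzyloxy)-6-hydroxy-4-(methoxymethoxy)phenyl]prop-2-en-1-one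
Conditions: KOH (aq. 50%), EtOH, rt to 50 °C; AcOH quench
Reagents that add atoms: none
Why: Claisen–Schmidt (crossed aldol) condensation of the methyl ketone enolate with the non-enolisable aldehyde, dehydration giving the (E)-enone; MOM and benzyl ethers are stable to base.

Step 4
Reactants: 5 (E)-1-[4-(benzyloxy)phenyl]-3-[2-(benzyloxy)-6-hydroxy-4-(methoxymethoxy)phenyl]prop-2-en-1-one
Product: 7 (R)-1-[4-(benzyloxy)phenyl]-3-[2-(benzyloxy)-6-hydroxy-4-(methoxymethoxy)phenyl]propan-1-ol, via saturated ketone 6 (not isolated)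
Conditions: RuCl[(R,R)-TsDPEN](p-cymene) (2 mol %), HCO2Na, H2O/MeOH, 40 °C
Reagents that add atoms: none
Why: Tandem asymmetric transfer hydrogenation with a Noyori–Ikariya catalyst: the ruthenium hydride first reduces the enone C=C by conjugate addition and then the aryl ketone through the six-membered CH/NH transition state, the (R,R)-ligand setting the (R)-carbinol.

Step 5
Reactants: 7 (R)-1-[4-(benzyloxy)phenyl]-3-[2-(benzyloxy)-6-hydroxy-4-(methoxymethoxy)phenyl]propan-1-ol
Product: 8 (S)-5-(benzyloxy)-2-[4-(benzyloxy)phenyl]-7-(methoxymethoxy)chromane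
Conditions: PPh3, DIAD, toluene/THF, 0 °C
Reagents that add atoms: none
Why: Intramolecular Mitsunobu etherification: the phenol displaces the activated benzylic oxygen by SN2 with inversion (6-exo-tet), so the (R)-alcohol should give the (S)-configured C2 while the pyran ring closes.

Step 6
Reactants: 8 (S)-5-(benzyloxy)-2-[4-(benzyloxy)phenyl]-7-(methoxymethoxy)chromane
Product: 9 (S)-5-(benzyloxy)-2-[4-(benzyloxy)phenyl]-8-bromo-7-(methoxymethoxy)chromane
Conditions: NBS (1.0 equiv), CH2Cl2, −78 to 0 °C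
Reagents that add atoms: N-bromosuccinimide, O=C1CCC(=O)N1Br
Why: Electrophilic aromatic bromination of the phloroglucinol-type ring A; by analogy with per-O-protected flavan-3-ols, C8 (between O1 and the 7-oxygen) should be attacked in preference to C6.

Step 7
Reactants: 9 (S)-5-(benzyloxy)-2-[4-(benzyloxy)phenyl]-8-bromo-7-(methoxymethoxy)chromane
Product: 10 (S)-5-(benzyloxy)-2-[4-(benzyloxy)phenyl]-8-bromochroman-7-ol
Conditions: conc. HCl (cat.), MeOH/THF, 40 °C
Reagents that add atoms: none
Why: Acid-catalysed acetal methanolysis removes only the MOM group; benzyl ethers, the aryl bromide and the cyclic benzylic ether should be stable to dilute acid at this temperature.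

Step 8
Reactants: 10 (S)-5-(benzyloxy)-2-[4-(benzyloxy)phenyl]-8-bromochroman-7-ol
Product: 13 (S)-5-(benzyloxy)-2-[4-(benzyloxy)phenyl]-8-(trimethylsilyl)chroman-7-yl trifluoromethanesulfonate, via aryl trimethylsilyl ether 11 (not isolated), via lithium 2-silylphenolate 12 (not isolated)
Conditions: HMDS, THF, 65 °C, evaporate; n-BuLi, THF, −100 to −78 °C; Tf2O, −100 °C to rt
Reagents that add atoms: hexamethyldisilazane (HMDS), C[Si](C)(C)N[Si](C)(C)C; trifluoromethanesulfonic anhydride (Tf2O), O=S(=O)(OS(=O)(=O)C(F)(F)F)C(F)(F)F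
Why: Standard one-pot preparation of a 2-silylaryl triflate from a 2-bromophenol: O-silylation, bromine–lithium exchange, 1,3 O-to-C silyl shift (retro-Brook rearrangement) and triflation of the phenolate, all at temperatures where the benzylic C2–H should not be attacked.

Step 9
Reactants: 14 1-[2,4-bis(benzyloxy)-6-hydroxyphenyl]ethan-1-one
Product: 15 1-[2-(allyloxy)-4,6-bis(benzyloxy)phenyl]ethan-1-one
Conditions: allyl bromide, K2CO3, DMF, 60 °C
Reagents that add atoms: allyl bromide, C=CCBr
Why: Williamson etherification of the chelated phenol under mild heating gives an ortho oxygen that can later be freed without touching the benzyl ethers.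

Step 10
Reactants: 15 1-[2-(allyloxy)-4,6-bis(benzyloxy)phenyl]ethan-1-one; 16 methyl 4-(benzyloxy)benzoate
Product: 17 1-[2-(allyloxy)-4,6-bis(benzyloxy)phenyl]-3-[4-(benzyloxy)phenyl]propane-1,3-dione
Conditions: NaH, THF, reflux; then aq. HCl
Reagents that add atoms: none
Why: Crossed Claisen condensation of the methyl ketone enolate with the non-enolisable benzoate, driven by deprotonation of the β-diketone product.

Step 11
Reactants: 17 1-[2-(allyloxy)-4,6-bis(benzyloxy)phenyl]-3-[4-(benzyloxy)phenyl]propane-1,3-dione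
Product: 18 1-[2-(allyloxy)-4,6-bis(benzyloxy)phenyl]-3-[4-(benzyloxy)phenyl]-2-(phenyliodonio)propane-1,3-dion-2-ide (phenyliodonium ylide of 17)
Conditions: PhI(OAc)2, KOH, MeOH, 0 °C
Reagents that add atoms: (diacetoxyiodo)benzene, CC(=O)OI(OC(C)=O)c1ccccc1
Why: Known formation of phenyliodonium ylides from 1,3-dicarbonyl compounds with PhI(OAc)2 and base; the stabilised ylide should separate from methanol and is used at once.

Step 12
Reactants: 13 (S)-5-(benzyloxy)-2-[4-(benzyloxy)phenyl]-8-(trimethylsilyl)chroman-7-yl trifluoromethanesulfonate; 18 phenyliodonium ylide of 17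
Product: 20 [(2S)-5-(benzyloxy)-2,8-bis[4-(benzyloxy)phenyl]-3,4-dihydro-2H-furo[2,3-h]chromen-9-yl][2-(allyloxy)-4,6-bis(benzyloxy)phenyl]methanone, via flavan 7,8-aryne 19 (not isolated)
Conditions: 13 (1.5 equiv), CsF (3 equiv), MeCN/toluene, rt
Reagents that add atoms: none
Why: Fluoride attacks silicon of 13 and triflate leaves, giving the 7,8-aryne 19. The enolate oxygen of the 4-benzyloxybenzoyl arm of 18 should add to C7, the aryne carbon remote from O1, because the C8a–O1 bond polarises and distorts the aryne so that negative charge builds at C8 (3-alkoxyaryne rule). The C8 aryl anion then displaces iodobenzene at the iodonio-bearing C3′ (aryl–vinyl coupling at trivalent iodine), closing the furan ring in a formally 5-endo ipso-substitution that leaves the C2′=C3′ double bond. The closest known reaction type is the CsF-mediated [3+2] annulation of 2-silylaryl triflates with phenyliodonium ylides of 1,3-dicarbonyl compounds to 3-acylbenzofurans. No stereocenter is formed and the (S)-C2 center is untouched under these neutral room-temperature conditions. The step needs aryne regiocontrol, secured by O1 on C8a, and the right choice of enolate oxygen, which should be secured because the di-ortho-substituted aroyl group is twisted and shields its own oxygen.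

Step 13
Reactants: 20 [(2S)-5-(benzyloxy)-2,8-bis[4-(benzyloxy)phenyl]-3,4-dihydro-2H-furo[2,3-h]chromen-9-yl][2-(allyloxy)-4,6-bis(benzyloxy)phenyl]methanone
Product: 21 [(2S)-5-(benzyloxy)-2,8-bis[4-(benzyloxy)phenyl]-3,4-dihydro-2H-furo[2,3-h]chromen-9-yl][2,4-bis(benzyloxy)-6-hydroxyphenyl]methanone
Conditions: Pd(PPh3)4 (5 mol %), morpholine, THF, rt
Reagents that add atoms: none
Why: Palladium-catalysed allyl transfer (Tsuji–Trost deallylation) to morpholine through a π-allyl complex frees only the allyl-protected phenol; benzyl ethers are untouched.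

Step 14
Reactants: 21 [(2S)-5-(benzyloxy)-2,8-bis[4-(benzyloxy)phenyl]-3,4-dihydro-2H-furo[2,3-h]chromen-9-yl][2,4-bis(benzyloxy)-6-hydroxyphenyl]methanone
Product: 23 (2S,2′R,3′R)-penta-O-benzyl ether of the target (all five phenols benzylated; C3′–OH free), via benzofuran 2′,3′-epoxide 22 (not isolated)
Conditions: trans-N,N′-bis(3,5-di-tert-butylsalicylidene)-1,2-cyclohexanediaminomanganese chloride (10 mol %; whichever enantiomer delivers the (3′R) product), m-CPBA, NMO, CH2Cl2, −78 to −40 °C
Reagents that add atoms: 3-chloroperoxybenzoic acid (m-CPBA), OOC(=O)c1cccc(Cl)c1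
Why: Proposed new method: a Jacobsen–Katsuki epoxidation in which the pentavalent oxomanganese species should transfer oxygen to one face of the benzofuran C2′=C3′ bond (a cyclic, cis, aryl-conjugated tetrasubstituted enol-ether olefin; closest known types are the salen-manganese epoxidation of indene, tetrasubstituted chromenes and isoflavones and the dioxirane epoxidation of benzofurans); the labile epoxide 22 should open at C2′ to the oxocarbenium ion stabilised by O7 and the 4-benzyloxyphenyl group, and the chelated ortho phenol then closes the pyranone ring (6-exo-trig) on the face opposite the C3′–O bond, so that C3′ (R) is set by the catalyst, C2′ (R) follows from the enforced cis fusion, and the remote C2 center exerts no bias (the catalyst enantiomer is chosen so that 22 is formed).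

Step 15
Reactants: 23 (2S,2′R,3′R)-penta-O-benzyl ether of the target
Product: 24 CNP0208300.2
Conditions: H2 (1 atm), Pd/C, EtOAc/MeOH, rt
Reagents that add atoms: none
Why: Hydrogenolysis of the five benzyl aryl ethers under neutral conditions; the cyclic benzylic C–O bonds at C2 and C2′ and the aryl ketone should react much more slowly, so the reaction is stopped after uptake of five equivalents of hydrogen and all three stereocenters stay untouched.

**Compound list**

1 | 2,4,6-trihydroxybenzaldehyde | O=Cc1c(O)cc(O)cc1O | starting material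
2 | 2,6-dihydroxy-4-(methoxymethoxy)benzaldehyde | O=Cc1c(O)cc(OCOC)cc1O | intermediate
3 | 2-(benzyloxy)-6-hydroxy-4-(methoxymethoxy)benzaldehyde | O=Cc1c(O)cc(OCOC)cc1OCc1ccccc1 | intermediate
4 | 1-[4-(benzyloxy)phenyl]ethan-1-one | CC(=O)c1ccc(OCc2ccccc2)cc1 | starting material
5 | (E)-1-[4-(benzyloxy)phenyl]-3-[2-(benzyloxy)-6-hydroxy-4-(methoxymethoxy)phenyl]prop-2-en-1-one | O=C(/C=C/c1c(O)cc(OCOC)cc1OCc1ccccc1)c1ccc(OCc2ccccc2)cc1 | intermediate
6 | 1-[4-(benzyloxy)phenyl]-3-[2-(benzyloxy)-6-hydroxy-4-(methoxymethoxy)phenyl]propan-1-one (saturated ketone, not isolated) | O=C(CCc1c(O)cc(OCOC)cc1OCc1ccccc1)c1ccc(OCc2ccccc2)cc1 | intermediate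
7 | (R)-1-[4-(benzyloxy)phenyl]-3-[2-(benzyloxy)-6-hydroxy-4-(methoxymethoxy)phenyl]propan-1-ol | O[C@H](CCc1c(O)cc(OCOC)cc1OCc1ccccc1)c1ccc(OCc2ccccc2)cc1 | intermediate
8 | (S)-5-(benzyloxy)-2-[4-(benzyloxy)phenyl]-7-(methoxymethoxy)chromane | COCOc1cc(OCc2ccccc2)c2c(c1)O[C@H](c1ccc(OCc3ccccc3)cc1)CC2 | intermediate
9 | (S)-5-(benzyloxy)-2-[4-(benzyloxy)phenyl]-8-bromo-7-(methoxymethoxy)chromane | COCOc1cc(OCc2ccccc2)c2c(c1Br)O[C@H](c1ccc(OCc3ccccc3)cc1)CC2 | intermediate
10 | (S)-5-(benzyloxy)-2-[4-(benzyloxy)phenyl]-8-bromochroman-7-ol | Oc1cc(OCc2ccccc2)c2c(c1Br)O[C@H](c1ccc(OCc3ccccc3)cc1)CC2 | intermediate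
11 | (S)-{[5-(benzyloxy)-2-[4-(benzyloxy)phenyl]-8-bromochroman-7-yl]oxy}trimethylsilane (not isolated) | C[Si](C)(C)Oc1cc(OCc2ccccc2)c2c(c1Br)O[C@H](c1ccc(OCc3ccccc3)cc1)CC2 | intermediate
12 | lithium (S)-5-(benzyloxy)-2-[4-(benzyloxy)phenyl]-8-(trimethylsilyl)chroman-7-olate (not isolated) | [Li+].[O-]c1cc(OCc2ccccc2)c2c(c1[Si](C)(C)C)O[C@H](c1ccc(OCc3ccccc3)cc1)CC2 | intermediate
13 | (S)-5-(benzyloxy)-2-[4-(benzyloxy)phenyl]-8-(trimethylsilyl)chroman-7-yl trifluoromethanesulfonate | C[Si](C)(C)c1c(OS(=O)(=O)C(F)(F)F)cc(OCc2ccccc2)c2c1O[C@H](c1ccc(OCc3ccccc3)cc1)CC2 | intermediate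
14 | 1-[2,4-bis(benzyloxy)-6-hydroxyphenyl]ethan-1-one | CC(=O)c1c(O)cc(OCc2ccccc2)cc1OCc1ccccc1 | starting material
15 | 1-[2-(allyloxy)-4,6-bis(benzyloxy)phenyl]ethan-1-one | CC(=O)c1c(OCC=C)cc(OCc2ccccc2)cc1OCc1ccccc1 | intermediate
16 | methyl 4-(benzyloxy)benzoate | COC(=O)c1ccc(OCc2ccccc2)cc1 | starting material
17 | 1-[2-(allyloxy)-4,6-bis(benzyloxy)phenyl]-3-[4-(benzyloxy)phenyl]propane-1,3-dione | O=C(CC(=O)c1c(OCC=C)cc(OCc2ccccc2)cc1OCc1ccccc1)c1ccc(OCc2ccccc2)cc1 | intermediate
18 | phenyliodonium ylide of 17 (zwitterion) | O=C([C-]([I+]c1ccccc1)C(=O)c1c(OCC=C)cc(OCc2ccccc2)cc1OCc1ccccc1)c1ccc(OCc2ccccc2)cc1 | intermediate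
19 | (S)-5-(benzyloxy)-2-[4-(benzyloxy)phenyl]-7,8-didehydrochromane (aryne, not isolated) | C1#CC2=C(CC[C@H](O2)c2ccc(OCc3ccccc3)cc2)C(OCc2ccccc2)=C1 | intermediate
20 | [(2S)-5-(benzyloxy)-2,8-bis[4-(benzyloxy)phenyl]-3,4-dihydro-2H-furo[2,3-h]chromen-9-yl][2-(allyloxy)-4,6-bis(benzyloxy)phenyl]methanone | O=C(c1c(OCC=C)cc(OCc2ccccc2)cc1OCc1ccccc1)c1c(-c2ccc(OCc3ccccc3)cc2)oc2cc(OCc3ccccc3)c3c(c12)O[C@H](c1ccc(OCc2ccccc2)cc1)CC3 | intermediate
21 | [(2S)-5-(benzyloxy)-2,8-bis[4-(benzyloxy)phenyl]-3,4-dihydro-2H-furo[2,3-h]chromen-9-yl][2,4-bis(benzyloxy)-6-hydroxyphenyl]methanone | O=C(c1c(O)cc(OCc2ccccc2)cc1OCc1ccccc1)c1c(-c2ccc(OCc3ccccc3)cc2)oc2cc(OCc3ccccc3)c3c(c12)O[C@H](c1ccc(OCc2ccccc2)cc1)CC3 | intermediate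
22 | C2′–C3′ epoxide of 21, oxygen on the face that becomes the (R)-C3′–OH (not isolated) | O=C(c1c(O)cc(OCc2ccccc2)cc1OCc1ccccc1)[C@@]12O[C@]1(c1ccc(OCc3ccccc3)cc1)Oc1cc(OCc3ccccc3)c3c(c12)O[C@H](c1ccc(OCc2ccccc2)cc1)CC3 | intermediate
23 | (2S,2′R,3′R)-penta-O-benzyl ether of the target: cis-fused furan/pyranone ketal–carbinol, benzyl on flavan 5-O, ring B 4-O, ring A′ 5′-O and 7′-O, ring B′ 4-O | O=C1c2c(OCc3ccccc3)cc(OCc3ccccc3)cc2O[C@@]2(c3ccc(OCc4ccccc4)cc3)Oc3cc(OCc4ccccc4)c4c(c3[C@@]12O)O[C@H](c1ccc(OCc2ccccc2)cc1)CC4 | intermediate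
24 | CNP0208300.2: (2S)-4′,5-dihydroxyflavan fused through O7–C2′ and C8–C3′ to the (2′R,3′R)-3′,5′,7′-trihydroxy-2′-(4-hydroxyphenyl)chroman-4′-one unit | O=C1c2c(O)cc(O)cc2O[C@@]2(c3ccc(O)cc3)Oc3cc(O)c4c(c3[C@@]12O)O[C@H](c1ccc(O)cc1)CC4 | target

**Step count and risks**

Total steps: 15. Longest linear sequence: 12 steps (steps 1–8 and 12–15, from 1 to 24); the ylide branch (steps 9–11) joins at step 12.

Steps most likely to fail:

1. Step 14 (proposed new method). Facial selection by the manganese catalyst may be poor on this push–pull tetrasubstituted olefin, the chelating ortho-hydroxyaryl ketone may bind and deactivate the catalyst, and a 1,2-acyl shift of the opened epoxide may compete with ketalisation. Fallback with known chemistry: starting from 21, the benzofuran would be oxidised with dimethyldioxirane (acetone/CH2Cl2, −40 to 0 °C), a known epoxidant for benzofurans and flavones that is not face-selective here. Both facial epoxides, 22 and the epimeric epoxide F1 (not isolated), should collapse to cis-fused ketals, namely 23 and the (2S,2′S,3′S) diastereomer F2. These differ in their relation to the fixed (S)-C2 center and would be separated as diastereomers by chromatography; 23 rejoins the route at step 15.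

2. Step 12. The ylide may react through the wrong enolate oxygen (giving the 2-(trioxygenated aryl)-3-(4-benzyloxybenzoyl) isomer), or it may decay by phenyl migration faster than it captures the aryne. Fallback: starting from bromophenol 10 and diketone 17, the furan ring would be built without an aryne. Copper-catalysed C-arylation of the diketone methylene at C8 (CuI, L-proline, K3PO4, DMSO, 90 °C) would give the C8-arylated diketone F3. Cyclodehydration of its C7 hydroxyl onto the less hindered 4-benzyloxybenzoyl carbonyl (PPTS, toluene, reflux) then returns to the route at 20.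

3. Step 5. Ionisation of the 4-alkoxybenzylic oxyphosphonium intermediate (SN1 pathway) would erode the enantiomeric purity of C2. Fallback: starting from chalcone 5, the C=C bond would be hydrogenated selectively (H2, RhCl(PPh3)3, toluene/EtOH) to the saturated ketone 6, now isolated. Cyclodehydration (PPTS, toluene, reflux) would give the 2-aryl-4H-chromene F4. Iridium-catalysed asymmetric hydrogenation of its C2=C3 bond (H2, [Ir(cod)(tBu-PHOX)]BArF, ligand enantiomer chosen for (S), CH2Cl2) sets C2 without any substitution at the stereocenter and returns to the route at 8.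

Further compounds
F1 | step 14 | C2′–C3′ epoxide of 21 with oxygen on the opposite face (not isolated) | O=C(c1c(O)cc(OCc2ccccc2)cc1OCc1ccccc1)[C@]12O[C@@]1(c1ccc(OCc3ccccc3)cc1)Oc1cc(OCc3ccccc3)c3c(c12)O[C@H](c1ccc(OCc2ccccc2)cc1)CC3
F2 | step 14 | (2S,2′S,3′S) diastereomer of 23 | O=C1c2c(OCc3ccccc3)cc(OCc3ccccc3)cc2O[C@]2(c3ccc(OCc4ccccc4)cc3)Oc3cc(OCc4ccccc4)c4c(c3[C@]12O)O[C@H](c1ccc(OCc2ccccc2)cc1)CC4
F3 | step 12 | 1-[2-(allyloxy)-4,6-bis(benzyloxy)phenyl]-3-[4-(benzyloxy)phenyl]-2-[(2S)-5-(benzyloxy)-2-[4-(benzyloxy)phenyl]-7-hydroxychroman-8-yl]propane-1,3-dione | O=C(C(C(=O)c1c(OCC=C)cc(OCc2ccccc2)cc1OCc1ccccc1)c1c(O)cc(OCc2ccccc2)c2c1O[C@H](c1ccc(OCc3ccccc3)cc1)CC2)c1ccc(OCc2ccccc2)cc1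
F4 | step 5 | 5-(benzyloxy)-2-[4-(benzyloxy)phenyl]-7-(methoxymethoxy)-4H-chromene | COCOc1cc(OCc2ccccc2)c2c(c1)OC(c1ccc(OCc3ccccc3)cc1)=CC2
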